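The earlier runs and the new flask were computed with constants of no real substance; noise was put on by code.

If a rate ignores both substrate and solid reagent, I ask whether catalyst or supply holds it.

| setting | Monday's | Sunday's | Friday's | flask |
|---|---|---|---|---|
| substrate | 0.025 M | 0.038 M | 0.050 M | 0.050 M |
| solid reagent | 0.050 M | 0.050 M | 0.10 M | 0.0500 M |
| free catalyst | 2.5 mM | 2.5 mM | 2.5 mM | 2.5 mM |
| remark | run made earlier | run made earlier | run made earlier |  |

| run | time / h | product / % | substrate / % |
|---|---|---|---|
| Monday's | 0.833 | 2.4 | 90.2 |
| Monday's | 1.50 | 8.8 | 86.6 |
| Monday's | 2.50 | 15.3 | 79.0 |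
| Monday's | 3.00 | 18.9 | 75.4 |
| Monday's | 4.00 | 27.2 | 68.5 |
| Sunday's | 0.333 | 0.7 | 95.7 |
| Sunday's | 1.00 | 3.1 | 92.6 |
| Sunday's | 2.00 | 7.8 | 86.8 |
| Sunday's | 3.00 | 14.0 | 81.3 |
| Sunday's | 4.00 | 19.6 | 76.4 |
| Friday's | 0.833 | 1.5 | 94.4 |
| Friday's | 1.50 | 3.5 | 92.4 |
| Friday's | 2.50 | 9.0 | 88.6 |
| Friday's | 3.00 | 10.1 | 84.7 |
| Friday's | 4.00 | 15.4 | 81.3 |

(standard deviation of a reading: 0.5 percentage points)

- amounts and yields of by-product count idle complex too
- given per volume of solution although it is solid: solid reagent
- steps thought possible: free catalyst + by-product <-> idle complex; solid reagent <-> coupling partner; substrate + free catalyst <-> catalyst intermediate A; catalyst intermediate D <-> free catalyst + product; catalyst intermediate C -> by-product + catalyst intermediate D; catalyst intermediate A -> catalyst intermediate B; coupling partner + catalyst intermediate B -> catalyst intermediate C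
- at the start none of the solid reagent is in solution
- no earlier run changes the charge of free catalyst; that part of a forecast is a guess

- factor on the rate of making product when 30 % of the substrate are converted if free catalyst is charged twice over
- factor on the rate when 30 % of the substrate are converted if free catalyst is charged at 12 mM instead

1. I read the slope of c(product) from the second reading to the last. Monday's gave 1.84 mM/h, Sunday's 2.09 mM/h, Friday's 2.38 mM/h. Yet Friday's held twice the substrate of Monday's and twice its solid reagent.

2. Their mean, 2.10 mM/h, I called the supply rate: the steady rate at which coupling partner reaches solution, taken as a reading. I assumed it does not grow with catalyst.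

3. In Friday's run, c(substrate) lost minus c(product) formed was 1.65 mM at the last reading. That is a bound share of 0.660 of the charge. Dividing gave the catalyst capacity, the rate with the whole charge bound: 3.19 mM/h.

4. The ratio of supply rate to capacity is the bound share by construction, so it tested nothing. My ground was the slopes: Friday's was 1.29 times Monday's, less than the rise in either charge. I took dissolution as the rate-limiting step and reckoned both factors near 1. Those slopes cannot tell supply from catalyst, and no run varied catalyst, so this was a guess.

5. The forecast differed: 1.85 (1.4 to 2.05) and 3.9 (2.2 to 4.9), saying “so I expect slightly sublinear scaling”.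

    free catalyst + by-product ⇌ idle complex (K = 4.40 /M, k = 1.40 /M/min)
    solid reagent ⇌ coupling partner, rate k2*(cs2 - [coupling partner]) while solid is left; crystals form when [coupling partner] > cs2 (solubility = 20.0 mM, k = 0.00200 /min)
    substrate + free catalyst ⇌ catalyst intermediate A (K = 19.0 /M, k = 11.0 /M/min)
    catalyst intermediate D ⇌ free catalyst + product (K = 1.70 M, k = 0.100 /min)
    catalyst intermediate C → by-product + catalyst intermediate D (k = 0.180 /min)
    catalyst intermediate A → catalyst intermediate B (k = 0.0890 /min)
    coupling partner + catalyst intermediate B → catalyst intermediate C (k = 43.0 /M/min)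

The doubled charge gave 1.07. When 30 % was converted in the flask, the rate was 2.21 mM/h and 28.2 % of the catalyst was free catalyst. At the supply rate, that conversion takes 7.13 h; the flask reached it at 6.52 h. At 12 mM, the capacity scales to 15.3 mM/h, and the supply rate is 0.137 of it. The factor there was 1.08.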